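**Retrosynthetic overview**

1. Numbering is that of tricyclo[5.4.0.0(2,8)]undecane: C-1 is the cyclobutane CH next to the C-11 ketone, C-2 is C–CH3, C-3 is CH–O-angeloyl, C-4 is CH2, C-5 is CH–O-epoxyacyl, C-6 is CMe2, C-7 and C-8 are cyclobutane CH, C-9=C-10 is the enone. The target is cut at the two ester C–O bonds to give the 3,5-anti diol, which comes from the 3-hydroxy-5-ketone by hydroxyl-directed reduction; the acids come from angelic acid and from asymmetric epoxidation of tiglyl alcohol.
2. In that ketol, C-3–C-4 (aldol) and C-1–C-7 (enolate alkylation) are cut together. This opens the seven-membered and the four-membered ring at once and leaves a monocyclic 3-methylcyclohex-2-enone that carries a CH(OMs)–CMe2–COCH3 chain and a C(CH3)–CHO group on adjacent carbons.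
3. The feature that allows this is the pair of quaternary carbons C-6 and C-2. C-6 leaves the C-5 ketone only its CH3 (the future C-4) to enolise, and C-2 makes the C-3 aldehyde non-enolisable. C-1, the α′-CH2 of the enone, sits 1,3-cis on the six-membered ring to the mesylate carbon C-7, and O-alkylation is excluded because it would give a bridgehead enol ether.
4. The monocycle comes from a cis-fused lactone acetal, in which C-7 is set by Grignard addition to the lactone and silane reduction, and the acetal is opened to a dithiane to free the carbinol. The lactone acetal comes from a Diels–Alder reaction of (E)-2-silyloxypenta-1,3-diene with (5S)-5-menthyloxy-4-methylfuran-2(5H)-one, which sets C-2 and C-8 from the acetal carbon.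
5. Ring order: six-membered ring (Diels–Alder), then a temporary lactone/tetrahydrofuran ring (removed later), then the seven- and four-membered rings together in the key step.

Key step: step 11

Remark: the 5S epimer of the menthyl acetal butenolide is assumed to be the one that crystallises with (+)-menthol, by mirror-image analogy with the parent 5-menthyloxyfuranone made from (−)-menthol.
Remark: the intramolecular aldol of step 11 is assumed to give the 3R carbinol; if the 3S epimer forms, it would be corrected by oxidation to the 3,5-dione and re-reduction.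

**Route**

Step 1
Reactants: 1 (E)-pent-3-en-2-one
Product: 2 (E)-tert-butyl(dimethyl)(penta-1,3-dien-2-yloxy)silane
Conditions: TBSOTf, Et3N, CH2Cl2, 0 °C
Reagents that add atoms: tert-butyldimethylsilyl triflate, CC(C)(C)[Si](C)(C)OS(=O)(=O)C(F)(F)F
Why: Soft enolisation of the methyl ketone silylates the cross-conjugated enolate on the CH3 side and leaves the E-propenyl group untouched, which is the standard preparation of 2-silyloxy-1,3-dienes and creates no stereocentre.

Step 2
Reactants: 3 5-hydroxy-4-methylfuran-2(5H)-one and 4 (+)-menthol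
Product: 5 (5S)-4-methyl-5-{[(1S,2R,5S)-5-methyl-2-(propan-2-yl)cyclohexyl]oxy}furan-2(5H)-one
Conditions: p-TsOH (cat.), toluene, reflux (Dean–Stark); crystallisation from hexane
Reagents that add atoms: none
Why: Acid-catalysed acetalisation of the cyclic pseudo-acid with the chiral alcohol gives both C-5 epimers, which interconvert through the oxocarbenium ion, so that crystallisation should collect the less soluble 5S epimer while the mother liquor is re-equilibrated (crystallisation-induced diastereomer transformation).

Step 3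
Reactants: 2 (E)-tert-butyl(dimethyl)(penta-1,3-dien-2-yloxy)silane and 5 (5S)-5-menthyloxy-4-methylfuran-2(5H)-one
Product: 6 cis-fused lactone acetal, 5-[(tert-butyldimethylsilyl)oxy]-3-[(1S,2R,5S)-menthyloxy]-3a,7-dimethyl-3a,4,7,7a-tetrahydro-2-benzofuran-1(3H)-one (menthyloxy, 3a-CH3 and H-7a on the convex face; 7-CH3 cis to the lactone carbonyl)
Conditions: toluene, BHT (cat.), 130 °C, sealed tube
Reagents that add atoms: none
Why: In this normal-electron-demand Diels–Alder reaction the CH2 terminus of the 2-silyloxydiene bonds to the β-carbon C-4 of the butenolide, the diene adds anti to the menthyloxy group and the cis dienophile gives the cis ring fusion, so the quaternary carbon and the ring-fusion CH are set in the absolute sense fixed by the acetal carbon, while the endo mode places the secondary CH3 cis to the lactone carbonyl (a centre erased in step 5).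

Step 4
Reactants: 6 cis-fused lactone acetal and 7 prenylmagnesium chloride
Product: 8 hemiketal, 5-[(tert-butyldimethylsilyl)oxy]-3-menthyloxy-3a,7-dimethyl-1-(2-methylbut-3-en-2-yl)-1,3,3a,4,7,7a-hexahydro-2-benzofuran-1-ol (anomer drawn with the carbon chain on the convex face)
Conditions: THF, −78 °C; then aq NH4Cl
Reagents that add atoms: none
Why: γ-Selective (SE2′) Grignard addition to the lactone carbonyl gives the α,α-dimethylallyl hemiketal, the magnesium hemiketalate being stable at −78 °C so that a second addition should not occur, and the anomeric configuration is of no consequence because this carbon is planarised in step 6.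

Step 5
Reactants: 8 hemiketal silyl enol ether
Product: 9 enone hemiketal, 1-hydroxy-3-menthyloxy-3a,7-dimethyl-1-(2-methylbut-3-en-2-yl)-3,3a,4,7a-tetrahydro-2-benzofuran-5(1H)-one
Conditions: Pd(OAc)2 (1.1 equiv), MeCN, 25 °C
Reagents that add atoms: none
Why: Saegusa–Ito oxidation of the regiodefined silyl enol ether left by the cycloaddition gives the 3-methylcyclohex-2-enone by β-hydride elimination from the palladium enolate and removes the secondary methyl stereocentre.

Step 6
Reactants: 9 enone hemiketal
Product: 10 tetrahydrofuran acetal, 3-menthyloxy-3a,7-dimethyl-1-(2-methylbut-3-en-2-yl)-3,3a,4,7a-tetrahydro-2-benzofuran-5(1H)-one (H-1, H-7a, 3a-CH3 and menthyloxy on the convex face; the carbon chain cis to the carbocycle)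
Conditions: Et3SiH, TMSOTf (cat.), CH2Cl2, −78 °C
Reagents that add atoms: none
Why: Silane reduction of the hemiketal through the cyclic oxocarbenium ion (ionic hydrogenation of a lactol) should deliver hydride to the convex face, anti to the adjacent ring-fusion C–C bond, which sets the ether methine (the future C-7) with the CMe2 chain cis to the carbocycle, the mixed acetal ionising more slowly than the tertiary hemiketal at this temperature.

Step 7
Reactants: 10 vinyl tetrahydrofuran acetal
Product: 11 methyl ketone, 3-menthyloxy-3a,7-dimethyl-1-(2-methyl-3-oxobutan-2-yl)-3,3a,4,7a-tetrahydro-2-benzofuran-5(1H)-one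
Conditions: PdCl2 (cat.), CuCl (cat.), O2 (1 atm), DMF/H2O, 25 °C
Reagents that add atoms: water, O
Why: Tsuji–Wacker oxidation converts the monosubstituted alkene into the methyl ketone with Markovnikov selectivity and does not touch the trisubstituted enone.

Step 8
Reactants: 11 methyl ketone acetal
Product: 12 (4R,5S)-5-(1,3-dithian-2-yl)-4-[(1S)-1-hydroxy-2,2-dimethyl-3-oxobutyl]-3,5-dimethylcyclohex-2-en-1-one
Conditions: HS(CH2)3SH, Sc(OTf)3 (cat.), CH2Cl2, −20 °C
Reagents that add atoms: propane-1,3-dithiol, SCCCS
Why: Lewis-acid-catalysed transthioacetalisation opens the cyclic mixed acetal at the aldehyde-level carbon, which is far more reactive than the hindered ketone or the enone, and so releases the carbinol and the auxiliary without touching a stereocentre.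

Step 9
Reactants: 12 hydroxy dithiane
Product: 13 (4R,5S)-5-(1,3-dithian-2-yl)-4-[(1S)-1-(methanesulfonyloxy)-2,2-dimethyl-3-oxobutyl]-3,5-dimethylcyclohex-2-en-1-one
Conditions: MsCl, Et3N, CH2Cl2, 0 °C
Reagents that add atoms: methanesulfonyl chloride, CS(=O)(=O)Cl
Why: Mesylation through sulfene tolerates the neopentyl-type secondary alcohol and proceeds with retention at the carbinol carbon.

Step 10
Reactants: 13 mesylate dithiane
Product: 14 (1S,2R)-2-[(1S)-1-(methanesulfonyloxy)-2,2-dimethyl-3-oxobutyl]-1,3-dimethyl-5-oxocyclohex-3-ene-1-carbaldehyde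
Conditions: MeI, CaCO3, MeCN/H2O, 45 °C
Reagents that add atoms: water, O
Why: S-Methylation of the dithiane and hydrolysis of the sulfonium ion (alkylative dethioacetalisation) liberate the non-enolisable aldehyde under buffered conditions that leave the mesylate and both ketones intact.

Step 11
Reactants: 14 keto aldehyde mesylate
Product: 16 (1R,2R,3R,7S,8R)-3-hydroxy-2,6,6,9-tetramethyltricyclo[5.4.0.0(2,8)]undec-9-ene-5,11-dione, via bicyclic lithium aldolate 15 (not isolated)
Conditions: lithium 2,2,6,6-tetramethylpiperidide (2.2 equiv), THF, −78 °C; then DMPU, −78 → 40 °C; aq NH4Cl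
Reagents that add atoms: none
Why: The hindered lithium amide removes the only two kinetically accessible acidic hydrogens, those of the side-chain CH3 (the other α-carbon of that ketone is the quaternary CMe2) and of the α′-CH2 of the enone, so that the enone is stored as its cross-conjugated enolate and can neither act as a Michael acceptor nor lose the mesylate by vinylogous elimination. The methyl-ketone enolate adds to the non-enolisable aldehyde on the quaternary ring carbon (7-exo-trig intramolecular aldol addition, which closes the seven-membered ring and gives aldolate 15), and on warming the α′-enolate carbon displaces the mesylate with inversion (4-exo-tet alkylation, which closes the cyclobutane). The closest known reaction types are the intramolecular aldol addition to medium rings and the base-induced keto-sulfonate cyclisation that closes the cyclobutane of copaene-, ylangene- and longipinene-type tricycles. C-3 is set in the lithium-bridged aldol transition state, in which the mesyloxy group shields the C-8 side so that both oxygens sit on the C-1 side; C-7 is set by inversion at the mesylate carbon (the reason for the configuration fixed in step 6), and C-1 by the requirement that the new bond be 1,3-cis to the side chain on the six-membered ring. The step needs C- and not O-alkylation, which is secured because O-alkylation would give a bridgehead enol ether, and it needs the methyl-ketone enolate not to attack the mesylate carbon, which is secured because the aldol addition is faster at −78 °C and ties this carbon up before the alkylation temperature is reached.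

Step 12
Reactants: 16 tricyclic ketol
Product: 17 (1R,2R,3R,5R,7S,8R)-3,5-dihydroxy-2,6,6,9-tetramethyltricyclo[5.4.0.0(2,8)]undec-9-en-11-one
Conditions: Me4NBH(OAc)3, MeCN/AcOH, −30 °C
Reagents that add atoms: none
Why: In the Evans–Saksena reduction the C-3 hydroxyl exchanges onto boron and hydride is delivered intramolecularly to the β-ketone through a chair-like six-membered transition state, which should give the 3,5-anti diol (5R) and leave the enone untouched.

Step 13
Reactants: 17 anti diol and 18 angelic acid
Product: 19 (1R,2R,3R,5R,7S,8R)-5-hydroxy-2,6,6,9-tetramethyl-11-oxotricyclo[5.4.0.0(2,8)]undec-9-en-3-yl (2Z)-2-methylbut-2-enoate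
Conditions: 2,4,6-trichlorobenzoyl chloride, Et3N, toluene, 25 °C; then 17, 75 °C
Reagents that add atoms: none
Why: Mixed-anhydride (Yamaguchi-type) esterification without a nucleophilic amine catalyst keeps the Z geometry of the angeloyl group and should acylate the C-3 hydroxyl, which is flanked by the tied-back cyclobutane carbon, in preference to the C-5 hydroxyl next to the gem-dimethyl carbon.

Step 14
Reactants: 20 (2E)-2-methylbut-2-en-1-ol
Product: 21 [(2R,3R)-2,3-dimethyloxiran-2-yl]methanol
Conditions: Ti(OiPr)4, D-(−)-diethyl tartrate, t-BuOOH, 4 Å molecular sieves, CH2Cl2, −20 °C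
Reagents that add atoms: tert-butyl hydroperoxide, CC(C)(C)OO
Why: Sharpless asymmetric epoxidation of the E-trisubstituted allylic alcohol with the D-(−)-tartrate ligand delivers oxygen to the face that gives the (2R,3R)-epoxy alcohol, the cis relation of the two methyl groups following from the E alkene.

Step 15
Reactants: 21 epoxy alcohol
Product: 22 (2S,3R)-2,3-dimethyloxirane-2-carboxylic acid
Conditions: RuCl3 (cat.), NaIO4, CCl4/MeCN/H2O, 25 °C
Reagents that add atoms: sodium periodate, [Na+].[O-][I](=O)(=O)=O; water, O
Why: Ruthenium tetroxide generated in the flask oxidises the primary alcohol to the carboxylic acid without opening the epoxide or touching its stereocentres, the C-2 descriptor changing only through the priority rules.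

Step 16
Reactants: 19 monoangelate and 22 epoxy acid
Product: 23 CNP0149458.1, (1R,2R,3R,5R,7S,8R)-5-{[(2S,3R)-2,3-dimethyloxirane-2-carbonyl]oxy}-2,6,6,9-tetramethyl-11-oxotricyclo[5.4.0.0(2,8)]undec-9-en-3-yl (2Z)-2-methylbut-2-enoate
Conditions: 2,4,6-trichlorobenzoyl chloride, Et3N, THF, 25 °C; then 19, DMAP, toluene, 60 °C
Reagents that add atoms: none
Why: Yamaguchi esterification with DMAP activation couples the hindered C-5 hydroxyl with the α,α-disubstituted epoxy acid, whose quaternary α-carbon cannot epimerise, to give the target.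

**Compound list**

1 | (E)-pent-3-en-2-one | C/C=C/C(C)=O | starting material
2 | (E)-tert-butyl(dimethyl)(penta-1,3-dien-2-yloxy)silane | C/C=C/C(=C)O[Si](C)(C)C(C)(C)C | intermediate
3 | 5-hydroxy-4-methylfuran-2(5H)-one (racemic pseudo-acid) | CC1=CC(=O)OC1O | starting material
4 | (+)-menthol, (1S,2R,5S)-5-methyl-2-(propan-2-yl)cyclohexan-1-ol | CC(C)[C@H]1CC[C@H](C)C[C@@H]1O | starting material
5 | (5S)-4-methyl-5-{[(1S,2R,5S)-5-methyl-2-(propan-2-yl)cyclohexyl]oxy}furan-2(5H)-one | CC1=CC(=O)O[C@@H]1O[C@H]2C[C@@H](C)CC[C@@H]2C(C)C | intermediate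
6 | cis-fused Diels–Alder adduct, 5-[(tert-butyldimethylsilyl)oxy]-3-menthyloxy-3a,7-dimethyl-3a,4,7,7a-tetrahydro-2-benzofuran-1(3H)-one (menthyloxy, 3a-CH3, H-7a on the convex face; 7-CH3 cis to the lactone carbonyl) | O=C1O[C@H](O[C@H]3C[C@@H](C)CC[C@@H]3C(C)C)[C@@]2(C)CC(O[Si](C)(C)C(C)(C)C)=C[C@@H](C)[C@@H]12 | intermediate
7 | prenylmagnesium chloride (3-methylbut-2-en-1-ylmagnesium chloride) | CC(C)=CC[Mg]Cl | starting material
8 | hemiketal silyl enol ether, 5-[(tert-butyldimethylsilyl)oxy]-3-menthyloxy-3a,7-dimethyl-1-(2-methylbut-3-en-2-yl)-1,3,3a,4,7,7a-hexahydro-2-benzofuran-1-ol | C=CC(C)(C)[C@]1(O)O[C@H](O[C@H]3C[C@@H](C)CC[C@@H]3C(C)C)[C@@]2(C)CC(O[Si](C)(C)C(C)(C)C)=C[C@@H](C)[C@@H]12 | intermediate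
9 | enone hemiketal, 1-hydroxy-3-menthyloxy-3a,7-dimethyl-1-(2-methylbut-3-en-2-yl)-3,3a,4,7a-tetrahydro-2-benzofuran-5(1H)-one | C=CC(C)(C)[C@]1(O)O[C@H](O[C@H]3C[C@@H](C)CC[C@@H]3C(C)C)[C@@]2(C)CC(=O)C=C(C)[C@@H]12 | intermediate
10 | tetrahydrofuran acetal, 3-menthyloxy-3a,7-dimethyl-1-(2-methylbut-3-en-2-yl)-3,3a,4,7a-tetrahydro-2-benzofuran-5(1H)-one (H-1, H-7a, 3a-CH3, menthyloxy on the convex face) | C=CC(C)(C)[C@H]1O[C@H](O[C@H]3C[C@@H](C)CC[C@@H]3C(C)C)[C@@]2(C)CC(=O)C=C(C)[C@@H]12 | intermediate
11 | 3-menthyloxy-3a,7-dimethyl-1-(2-methyl-3-oxobutan-2-yl)-3,3a,4,7a-tetrahydro-2-benzofuran-5(1H)-one (configuration as 10) | CC(=O)C(C)(C)[C@H]1O[C@H](O[C@H]3C[C@@H](C)CC[C@@H]3C(C)C)[C@@]2(C)CC(=O)C=C(C)[C@@H]12 | intermediate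
12 | (4R,5S)-5-(1,3-dithian-2-yl)-4-[(1S)-1-hydroxy-2,2-dimethyl-3-oxobutyl]-3,5-dimethylcyclohex-2-en-1-one | CC(=O)C(C)(C)[C@@H](O)[C@@H]1C(C)=CC(=O)C[C@]1(C)C1SCCCS1 | intermediate
13 | (4R,5S)-5-(1,3-dithian-2-yl)-4-[(1S)-1-(methanesulfonyloxy)-2,2-dimethyl-3-oxobutyl]-3,5-dimethylcyclohex-2-en-1-one | CC(=O)C(C)(C)[C@@H](OS(C)(=O)=O)[C@@H]1C(C)=CC(=O)C[C@]1(C)C1SCCCS1 | intermediate
14 | (1S,2R)-2-[(1S)-1-(methanesulfonyloxy)-2,2-dimethyl-3-oxobutyl]-1,3-dimethyl-5-oxocyclohex-3-ene-1-carbaldehyde | CC(=O)C(C)(C)[C@@H](OS(C)(=O)=O)[C@@H]1C(C)=CC(=O)C[C@]1(C)C=O | intermediate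
15 | cis-fused six-seven bicyclic ketol mesylate (seven-membered ring closed, cyclobutane still open), formed as its lithium alkoxide and enolate; drawn as the neutral alcohol | O[C@@H]1CC(=O)C(C)(C)[C@@H](OS(C)(=O)=O)[C@@H]2C(C)=CC(=O)C[C@@]21C | intermediate
16 | (1R,2R,3R,7S,8R)-3-hydroxy-2,6,6,9-tetramethyltricyclo[5.4.0.0(2,8)]undec-9-ene-5,11-dione | O[C@@H]1CC(=O)C(C)(C)[C@@H]2[C@H]3C(=O)C=C(C)[C@@H]2[C@]31C | intermediate
17 | (1R,2R,3R,5R,7S,8R)-3,5-dihydroxy-2,6,6,9-tetramethyltricyclo[5.4.0.0(2,8)]undec-9-en-11-one | O[C@@H]1C[C@@H](O)C(C)(C)[C@@H]2[C@H]3C(=O)C=C(C)[C@@H]2[C@]31C | intermediate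
18 | angelic acid, (2Z)-2-methylbut-2-enoic acid | C/C=C(/C)C(=O)O | starting material
19 | (1R,2R,3R,5R,7S,8R)-5-hydroxy-2,6,6,9-tetramethyl-11-oxotricyclo[5.4.0.0(2,8)]undec-9-en-3-yl (2Z)-2-methylbut-2-enoate | C/C=C(/C)C(=O)O[C@@H]1C[C@@H](O)C(C)(C)[C@@H]2[C@H]3C(=O)C=C(C)[C@@H]2[C@]31C | intermediate
20 | (2E)-2-methylbut-2-en-1-ol (tiglyl alcohol) | C/C=C(\C)CO | starting material
21 | [(2R,3R)-2,3-dimethyloxiran-2-yl]methanol | OC[C@@]1(C)O[C@@H]1C | intermediate
22 | (2S,3R)-2,3-dimethyloxirane-2-carboxylic acid | OC(=O)[C@@]1(C)O[C@@H]1C | intermediate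
23 | CNP0149458.1, (1R,2R,3R,5R,7S,8R)-5-{[(2S,3R)-2,3-dimethyloxirane-2-carbonyl]oxy}-2,6,6,9-tetramethyl-11-oxotricyclo[5.4.0.0(2,8)]undec-9-en-3-yl (2Z)-2-methylbut-2-enoate | C/C=C(/C)C(=O)O[C@@H]1C[C@@H](OC(=O)[C@@]2(C)O[C@@H]2C)C(C)(C)[C@@H]2[C@H]3C(=O)C=C(C)[C@@H]2[C@]31C | target

**Step count**

Total steps: 16. Longest linear sequence: 13 steps (steps 1, 3 to 13 and 16).

**Steps most likely to fail**

Step 11. The 4-exo-tet displacement at the hindered mesylate carbon may be too slow. Retro-aldol, followed by attack of the methyl-ketone enolate on the mesylate carbon, or base-induced loss of the mesylate could then overtake it. The fallback separates the two ring closures and removes the competing enolate. It sets out from 10, before the methyl ketone exists. Transthioacetalisation (propane-1,3-dithiol, Sc(OTf)3 cat.) should give the vinyl hydroxy dithiane F1, and mesylation the vinyl mesylate F2. Lithium 2,2,6,6-tetramethylpiperidide (1.1 equiv, THF/DMPU, −78 → 40 °C) then forms only the α′-enolate of the enone, which closes the cyclobutane by intramolecular alkylation to the bicyclo[3.1.1]heptenone dithiane F3. Alkylative dethioacetalisation (MeI, CaCO3) should give the bicyclic aldehyde F4, and Tsuji–Wacker oxidation (PdCl2, CuCl, O2) the bicyclic keto aldehyde F5. A separate intramolecular aldol addition (1 equiv of the same lithium amide, −78 °C) closes the seven-membered ring; the side-chain CH3 is then the only kinetically enolisable position, because C-1 and C-8 are bridgeheads. This comes back to the route at 16.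

Step 3. The cycloaddition to the β,β-disubstituted butenolide may be too slow to compete with thermal decomposition or polymerisation of the silyloxydiene. The fallback replaces the pericyclic reaction by an anionic stepwise annulation and sets out from 1 and 5. The kinetic lithium dienolate of 1 (lithium diisopropylamide, THF, −78 °C) adds in a Michael reaction to C-4 of 5, anti to the menthyloxy group. The lactone enolate so formed closes the six-membered ring by a second, intramolecular Michael addition to the propenyl ketone (double Michael annulation). The resulting ring-ketone enolate is silylated in the same flask with TBSCl, which comes back to the route at 6 without a new isolated compound.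

Step 13. Discrimination between the two hindered secondary hydroxyls may be insufficient, giving acylation at C-5 or at both positions. The fallback differentiates the two oxygens by construction and sets out from 16, before the reduction. Evans–Tishchenko reduction (SmI2 cat., acetaldehyde, THF, −10 °C) reduces the C-5 ketone anti by intramolecular hydride transfer and leaves the acyl group on O-3, giving the monoacetate F6. Yamaguchi esterification of the only free hydroxyl (C-5) with 22 should give the acetate epoxy ester F7. Selective methanolysis of the unhindered acetate (K2CO3, MeOH, 0 °C) should give the C-3 alcohol F8, and mixed-anhydride esterification with 18, as in step 13, comes back to the route at 23.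

Further compounds
F1 | step 11 | (4R,5S)-5-(1,3-dithian-2-yl)-4-[(1S)-1-hydroxy-2,2-dimethylbut-3-en-1-yl]-3,5-dimethylcyclohex-2-en-1-one | C=CC(C)(C)[C@@H](O)[C@@H]1C(C)=CC(=O)C[C@]1(C)C1SCCCS1
F2 | step 11 | (4R,5S)-5-(1,3-dithian-2-yl)-4-[(1S)-1-(methanesulfonyloxy)-2,2-dimethylbut-3-en-1-yl]-3,5-dimethylcyclohex-2-en-1-one | C=CC(C)(C)[C@@H](OS(C)(=O)=O)[C@@H]1C(C)=CC(=O)C[C@]1(C)C1SCCCS1
F3 | step 11 | 6-(1,3-dithian-2-yl)-4,6-dimethyl-7-(2-methylbut-3-en-2-yl)bicyclo[3.1.1]hept-3-en-2-one (dithianyl and alkyl groups anti to the enone bridge, facing each other) | C=CC(C)(C)[C@@H]1[C@H]2C(=O)C=C(C)[C@@H]1[C@@]2(C)C1SCCCS1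
F4 | step 11 | 2,6-dimethyl-7-(2-methylbut-3-en-2-yl)-4-oxobicyclo[3.1.1]hept-2-ene-6-carbaldehyde (configuration as F3) | C=CC(C)(C)[C@@H]1[C@H]2C(=O)C=C(C)[C@@H]1[C@@]2(C)C=O
F5 | step 11 | 2,6-dimethyl-7-(2-methyl-3-oxobutan-2-yl)-4-oxobicyclo[3.1.1]hept-2-ene-6-carbaldehyde (configuration as F3) | CC(=O)C(C)(C)[C@@H]1[C@H]2C(=O)C=C(C)[C@@H]1[C@@]2(C)C=O
F0 | step 3 | none | none
F6 | step 13 | (1R,2R,3R,5R,7S,8R)-5-hydroxy-2,6,6,9-tetramethyl-11-oxotricyclo[5.4.0.0(2,8)]undec-9-en-3-yl acetate | CC(=O)O[C@@H]1C[C@@H](O)C(C)(C)[C@@H]2[C@H]3C(=O)C=C(C)[C@@H]2[C@]31C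
F7 | step 13 | (1R,2R,3R,5R,7S,8R)-3-acetoxy-2,6,6,9-tetramethyl-11-oxotricyclo[5.4.0.0(2,8)]undec-9-en-5-yl (2S,3R)-2,3-dimethyloxirane-2-carboxylate | CC(=O)O[C@@H]1C[C@@H](OC(=O)[C@@]2(C)O[C@@H]2C)C(C)(C)[C@@H]2[C@H]3C(=O)C=C(C)[C@@H]2[C@]31C
F8 | step 13 | (1R,2R,3R,5R,7S,8R)-3-hydroxy-2,6,6,9-tetramethyl-11-oxotricyclo[5.4.0.0(2,8)]undec-9-en-5-yl (2S,3R)-2,3-dimethyloxirane-2-carboxylate | O[C@@H]1C[C@@H](OC(=O)[C@@]2(C)O[C@@H]2C)C(C)(C)[C@@H]2[C@H]3C(=O)C=C(C)[C@@H]2[C@]31C
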